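The route rests on one disconnection, the O1–C2 ether bond of ring C, leading back to an acyclic (R)-1,3-diarylpropan-1-ol with a single free phenol on ring A. The key step is an intramolecular Mitsunobu etherification that, in one operation under neutral, prenyl-tolerant conditions, forms O1–C2, closes the pyran ring and installs the (2S) centre by inversion. It exploits two features: ring B is oxygenated only at C3' and C5', so benzylic C2 cannot ionise and substitution stays SN2; and the only unprotected phenol is the one flanked by the C8 prenyl group, which fixes the regiochemistry. The precursor comes from a Claisen–Schmidt condensation and a tandem asymmetric transfer hydrogenation.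

Key step: step 6

Assumption: 1-(3-hydroxy-5-methoxyphenyl)ethan-1-one is taken as a catalogue compound, and flavan numbering (O1, C2–C4, C4a, C5–C8, C8a; ring B primed) is used throughout.

Step 1
Reactants: 1 2,4,6-trihydroxybenzaldehyde; 2 prenyl bromide (1-bromo-3-methylbut-2-ene)
Product: 3 2,4,6-trihydroxy-3-(3-methylbut-2-en-1-yl)benzaldehyde
Conditions: 2 (0.9 equiv), 10% aq. KOH, 0 °C to rt
Reagents that add atoms: none
Why: C-alkylation of the phloroglucinolate (Friedel–Crafts-type C-allylation), in which water hydrogen-bonds the oxygens so that the soft allylic bromide is attacked by ring carbon, C3 and C5 being equivalent so that only one mono-C-prenyl isomer can form and a slight deficit of 2 limiting double prenylation.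

Step 2
Reactants: 3 2,4,6-trihydroxy-3-(3-methylbut-2-en-1-yl)benzaldehyde
Product: 4 2-hydroxy-4,6-bis(methoxymethoxy)-3-(3-methylbut-2-en-1-yl)benzaldehyde
Conditions: MOMCl (2.2 equiv), K2CO3, acetone, 0 °C to rt
Reagents that add atoms: chloromethyl methyl ether (MOMCl), COCCl
Why: Williamson-type O-alkylation under weak base, which should cap the 4-OH (para to the formyl group, most acidic) and then the 6-OH (next to a ring hydrogen), while the 2-OH, pressed by the neighbouring prenyl group into a strong hydrogen bond with the formyl oxygen, is the least nucleophilic and stays free.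

Step 3
Reactants: 5 1-(3-hydroxy-5-methoxyphenyl)ethan-1-one
Product: 6 1-[3-methoxy-5-(methoxymethoxy)phenyl]ethan-1-one
Conditions: MOMCl (1.2 equiv), K2CO3, acetone, rt
Reagents that add atoms: chloromethyl methyl ether (MOMCl), COCCl
Why: Williamson-type O-alkylation of the only phenol, giving an acetal that masks the ring B hydroxyl through the basic condensation and the Mitsunobu step and is removed with the other two at the end.

Step 4
Reactants: 4 2-hydroxy-4,6-bis(methoxymethoxy)-3-(3-methylbut-2-en-1-yl)benzaldehyde; 6 1-[3-methoxy-5-(methoxymethoxy)phenyl]ethan-1-one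
Product: 7 (E)-3-[2-hydroxy-4,6-bis(methoxymethoxy)-3-(3-methylbut-2-en-1-yl)phenyl]-1-[3-methoxy-5-(methoxymethoxy)phenyl]prop-2-en-1-one
Conditions: KOH (50% aq.), EtOH, rt to 40 °C
Reagents that add atoms: none
Why: Claisen–Schmidt (crossed aldol) condensation in which only 6 can enolise and 4 has no α-hydrogen, E1cB dehydration of the aldol giving the conjugated E-enone while the MOM acetals, the aryl methyl ether and the prenyl group are inert to hydroxide.

Step 5
Reactants: 7 (E)-3-[2-hydroxy-4,6-bis(methoxymethoxy)-3-(3-methylbut-2-en-1-yl)phenyl]-1-[3-methoxy-5-(methoxymethoxy)phenyl]prop-2-en-1-one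
Product: 9 (1R)-3-[2-hydroxy-4,6-bis(methoxymethoxy)-3-(3-methylbut-2-en-1-yl)phenyl]-1-[3-methoxy-5-(methoxymethoxy)phenyl]propan-1-ol, via saturated ketone 8 (not isolated)
Conditions: RuCl[(R,R)-TsDPEN](p-cymene) (3 mol %), HCO2H/Et3N (1:1), EtOAc, 40 °C
Reagents that add atoms: none
Why: Tandem Noyori–Ikariya asymmetric transfer hydrogenation, in which the bifunctional Ru–H/N–H species first transfers hydride 1,4 to the enone (the isolated prenyl alkene cannot accept an outer-sphere hydride) and then reduces the aryl alkyl ketone 8 through the six-membered transition state whose CH/π contact between the p-cymene ligand and the ring B aryl makes the (R,R) catalyst deliver the (R)-carbinol.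

Step 6
Reactants: 9 (1R)-3-[2-hydroxy-4,6-bis(methoxymethoxy)-3-(3-methylbut-2-en-1-yl)phenyl]-1-[3-methoxy-5-(methoxymethoxy)phenyl]propan-1-ol
Product: 10 (2S)-2-[3-methoxy-5-(methoxymethoxy)phenyl]-5,7-bis(methoxymethoxy)-8-(3-methylbut-2-en-1-yl)-3,4-dihydro-2H-chromene
Conditions: PPh3 (1.5 equiv), DIAD (1.5 equiv), THF (0.01 M), 0 °C to rt
Reagents that add atoms: none
Why: PPh3 and DIAD form the betaine, which deprotonates the lone free phenol and turns the secondary benzylic hydroxyl of 9 into an alkoxyphosphonium leaving group; the tethered phenoxide then displaces Ph3P=O by backside attack, forming O1–C2. The closest known reaction type is the intramolecular Mitsunobu etherification (cyclodehydration) of 1-aryl-3-(2-hydroxyaryl)propan-1-ols to 2-arylchromans. Ring C, the only ring closed, forms in the 6-exo-tet mode. The new C2 stereocenter is controlled by the (R)-carbinol centre of 9, which is inverted in the SN2 event to give (2S). The step needs SN2 over ionisation or E2, closure through the oxygen next to the prenyl group, and intra- over intermolecular alkylation; these are secured by the C3'/C5'-only oxygenation of ring B, which denies a benzylic cation at C2 any quinone-methide-type stabilisation, by MOM caps on every other phenol, and by high dilution. The neutral, non-electrophilic conditions should leave the prenyl alkene and the MOM acetals untouched.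

Step 7
Reactants: 10 (2S)-2-[3-methoxy-5-(methoxymethoxy)phenyl]-5,7-bis(methoxymethoxy)-8-(3-methylbut-2-en-1-yl)-3,4-dihydro-2H-chromene
Product: 11 (2S)-2-(3-hydroxy-5-methoxyphenyl)-8-(3-methylbut-2-en-1-yl)-3,4-dihydro-2H-chromene-5,7-diol (CNP0173255.1)
Conditions: HCl (1.25 M in MeOH), MeOH, 35 °C
Reagents that add atoms: none
Why: Acid-catalysed acetal cleavage (transacetalisation to dimethoxymethane) frees the three phenols, methanol trapping the methoxymethyl cation before it can alkylate the electron-rich ring A, while dilute acid at mild temperature should neither add the 7-OH across the prenyl alkene nor ionise the C2–O1 bond, whose benzylic cation ring B cannot stabilise, so the (2S) centre is retained.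

Compound list
1 | 2,4,6-trihydroxybenzaldehyde | O=Cc1c(O)cc(O)cc1O | starting material
2 | prenyl bromide (1-bromo-3-methylbut-2-ene) | CC(C)=CCBr | starting material
3 | 2,4,6-trihydroxy-3-(3-methylbut-2-en-1-yl)benzaldehyde | O=Cc1c(O)cc(O)c(CC=C(C)C)c1O | intermediate
4 | 2-hydroxy-4,6-bis(methoxymethoxy)-3-(3-methylbut-2-en-1-yl)benzaldehyde | O=Cc1c(O)c(CC=C(C)C)c(OCOC)cc1OCOC | intermediate
5 | 1-(3-hydroxy-5-methoxyphenyl)ethan-1-one | CC(=O)c1cc(O)cc(OC)c1 | starting material
6 | 1-[3-methoxy-5-(methoxymethoxy)phenyl]ethan-1-one | CC(=O)c1cc(OC)cc(OCOC)c1 | intermediate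
7 | (E)-3-[2-hydroxy-4,6-bis(methoxymethoxy)-3-(3-methylbut-2-en-1-yl)phenyl]-1-[3-methoxy-5-(methoxymethoxy)phenyl]prop-2-en-1-one | COCOc1cc(OC)cc(c1)C(=O)/C=C/c1c(O)c(CC=C(C)C)c(OCOC)cc1OCOC | intermediate
8 | 3-[2-hydroxy-4,6-bis(methoxymethoxy)-3-(3-methylbut-2-en-1-yl)phenyl]-1-[3-methoxy-5-(methoxymethoxy)phenyl]propan-1-one (saturated ketone, not isolated) | COCOc1cc(OC)cc(c1)C(=O)CCc1c(O)c(CC=C(C)C)c(OCOC)cc1OCOC | intermediate
9 | (1R)-3-[2-hydroxy-4,6-bis(methoxymethoxy)-3-(3-methylbut-2-en-1-yl)phenyl]-1-[3-methoxy-5-(methoxymethoxy)phenyl]propan-1-ol | COCOc1cc(OC)cc(c1)[C@H](O)CCc1c(O)c(CC=C(C)C)c(OCOC)cc1OCOC | intermediate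
10 | (2S)-2-[3-methoxy-5-(methoxymethoxy)phenyl]-5,7-bis(methoxymethoxy)-8-(3-methylbut-2-en-1-yl)-3,4-dihydro-2H-chromene | COCOc1cc(OC)cc(c1)[C@@H]1CCc2c(OCOC)cc(OCOC)c(CC=C(C)C)c2O1 | intermediate
11 | (2S)-2-(3-hydroxy-5-methoxyphenyl)-8-(3-methylbut-2-en-1-yl)-3,4-dihydro-2H-chromene-5,7-diol (CNP0173255.1) | COc1cc(O)cc([C@@H]2CCc3c(O)cc(O)c(CC=C(C)C)c3O2)c1 | target

Total step count: 7. Longest linear sequence: 6 steps (from 1 through steps 1, 2, 4, 5, 6 and 7); step 3 prepares the ring B partner.

Steps most likely to fail

Step 6 (key ring closure). The activated benzylic carbinol may undergo E2 loss to the styrene, or the hindered phenoxide may react so slowly that intermolecular alkylation takes over. The fallback sets out from 9 and returns at 10 by a one-pot Williamson closure through a sulfonate. The dianion of 9 (NaH, 2.2 equiv, THF, 0 °C) is treated with 1-(p-toluenesulfonyl)imidazole (1.0 equiv). The more basic benzylic alkoxide should be sulfonylated with retention to the (R)-benzylic tosylate F1. F1 is not isolated, because the neighbouring sodium phenoxide displaces tosylate in a 6-exo-tet SN2 step with inversion to give 10. Any premature cyclisation leads to the same enantiomer.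

Step 5 (tandem transfer hydrogenation). Hydride transfer to the β-carbon of the donor-rich enone may be slow, so that 1,2-reduction to the allylic alcohol or incomplete conversion competes and the enantiopurity of the carbinol suffers. The fallback sets out from 7 and returns at 9 by separating the two reductions; it makes no compound outside the list (F0). Hydrogenation with RhCl(PPh3)3 (H2, 1 atm, benzene/EtOH, rt) should saturate only the disubstituted enone alkene and leave the trisubstituted prenyl alkene, and the saturated ketone 8 is isolated this time. Corey–Bakshi–Shibata reduction then sets the (R)-carbinol 9, using (S)-1-methyl-3,3-diphenyl-tetrahydro-1H,3H-pyrrolo[1,2-c][1,3,2]oxazaborole ((S)-Me-CBS) and BH3·SMe2 in THF at −20 °C, with one extra equivalent of borane for the phenol.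

Step 2 (regioselective protection). The second MOM group may go onto the hydroxyl next to the prenyl chain, or mixtures may form; this would move the ring-closing oxygen and end in the 6-prenyl series. The fallback sets out from 1 and returns at 4, replacing steps 1 and 2 by an aromatic Claisen rearrangement whose regiochemistry is fixed by the oxygen that carries the migrating group. Bis-protection of 1 (MOMCl, K2CO3, acetone) gives 2-hydroxy-4,6-bis(methoxymethoxy)benzaldehyde F2. O-alkylation of the remaining phenol with 3-chloro-3-methylbut-1-yne (CuCl2 cat., DBU, MeCN, 0 °C) gives the 1,1-dimethylpropargyl ether F3. Semi-hydrogenation (H2, Pd/CaCO3 poisoned with Pb(OAc)2, quinoline, EtOAc) gives the 1,1-dimethylallyl ether F4. Heating (N,N-diethylaniline, 130 °C) should bring about the [3,3] shift to C3, the only unsubstituted ortho carbon, which places a linear prenyl group next to the liberated hydroxyl, that is 4.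

Further compounds
F1 | step 6 | (1R)-3-[2-hydroxy-4,6-bis(methoxymethoxy)-3-(3-methylbut-2-en-1-yl)phenyl]-1-[3-methoxy-5-(methoxymethoxy)phenyl]propyl 4-methylbenzenesulfonate (present as its sodium phenoxide, not isolated) | COCOc1cc(OC)cc(c1)[C@H](OS(=O)(=O)c1ccc(C)cc1)CCc1c(O)c(CC=C(C)C)c(OCOC)cc1OCOC
F0 | step 5 | none | none
F2 | step 2 | 2-hydroxy-4,6-bis(methoxymethoxy)benzaldehyde | O=Cc1c(O)cc(OCOC)cc1OCOC
F3 | step 2 | 4,6-bis(methoxymethoxy)-2-[(2-methylbut-3-yn-2-yl)oxy]benzaldehyde | O=Cc1c(OC(C)(C)C#C)cc(OCOC)cc1OCOC
F4 | step 2 | 4,6-bis(methoxymethoxy)-2-[(2-methylbut-3-en-2-yl)oxy]benzaldehyde | O=Cc1c(OC(C)(C)C=C)cc(OCOC)cc1OCOC
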